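**Retrosynthetic overview**

1. Target ⇐ α-face epoxidation of the C8=C9 alkene of the 6-benzoate ⇐ selective benzoylation of dauc-8-ene-4β,6α-diol.
2. Seven-membered ring (formed second) ⇐ ring-closing metathesis at C8=C9 of a cyclopentane with trans-disposed allyl (on C1) and 1-hydroxy-3-methylbut-3-enyl (on C5) chains ⇐ methallylboration of the C6 aldehyde.
3. C1 quaternary centre and C5 ⇐ conjugate methylation of a 2-allyl-5-hydroxy-5-isopropylcyclopentene-1-carbaldehyde anti to isopropyl, then equilibration at C5.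
4. Five-membered ring (formed first), key disconnection: C1–C2 and C4–C5 made in one operation from the zinc homoenolate of 1-isopropylcyclopropanol (nucleophilic β-carbon of a ketone) and the β-carbon of an alkynyl Weinreb amide.
5. Building blocks: pent-1-en-4-yne plus the Weinreb carbamoyl chloride; methyl 2-methylpropanoate plus EtMgBr (Kulinkovich); oxirane closed last.

Assumption: daucane numbering is used for the skeleton (C1 methyl-bearing ring-fusion carbon, C4 carbinol carbon with isopropyl, C5 ring-fusion CH, C6 benzoyloxy carbon, C8/C9 oxirane carbons), and β is the face of the C1 methyl group.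

**Route**

Step 1
Reactants: 1 pent-1-en-4-yne
Product: 3 N-methoxy-N-methylhex-5-en-2-ynamide, via lithium pent-4-en-1-yn-1-ide 2 (not isolated)
Conditions: n-BuLi (1.0 equiv), THF, −78 °C; then ClC(O)N(OMe)Me, −78 → 0 °C
Reagents that add atoms: N-methoxy-N-methylcarbamoyl chloride, CN(OC)C(=O)Cl
Why: Acetylide acylation, in which n-BuLi removes only the terminal alkyne hydrogen at −78 °C and the lithium acetylide is acylated once because the Weinreb amide product resists a second addition; no stereocentre is formed.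

Step 2
Reactants: 4 methyl 2-methylpropanoate
Product: 5 1-(propan-2-yl)cyclopropan-1-ol
Conditions: EtMgBr (2.4 equiv), Ti(OiPr)4 (0.2 equiv), Et2O, 0 → 23 °C; then H2O
Reagents that add atoms: ethylmagnesium bromide, CC[Mg]Br
Why: Kulinkovich cyclopropanation, in which the titanacyclopropane made from two ethyl groups acts as a 1,2-dicarbanion towards the ester; no stereocentre is formed.

Step 3
Reactants: 3 N-methoxy-N-methylhex-5-en-2-ynamide; 5 1-(propan-2-yl)cyclopropan-1-ol
Product: 10 (5R)-5-hydroxy-N-methoxy-N-methyl-5-(propan-2-yl)-2-(prop-2-en-1-yl)cyclopent-1-ene-1-carboxamide, via zinc bis(1-isopropylcyclopropanolate) 6 (not isolated), via bis(4-methyl-3-oxopentyl)zinc 7 (not isolated), via alkenylzinc adduct 8 (not isolated), via zinc alkoxide 9 (not isolated)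
Conditions: 5 (2.2 equiv), Et2Zn (1.1 equiv), THF, 0 → 23 °C; then 3, Cu(OAc)2 (5 mol %), DTBM-SEGPHOS (6 mol %; antipode to be fixed on the first run so that the 5R carbinol results), −20 → 23 °C; pH 7 buffer
Reagents that add atoms: none
Why: Proposed new method: Et2Zn deprotonates 5 and strain-driven ring opening gives the zinc homoenolate 7, whose β-carbon is passed to copper and adds syn across the alkyne at the β-carbon of the alkynamide, which leaves the metal-bearing carbon cis to the keto chain so that it closes the cyclopentene by 1,2-addition to the isopropyl ketone inside the chiral bisphosphine–copper pocket and sets the tertiary carbinol centre (5R), the closest known reaction types being the cobalt–diphosphine [3+2] annulation of cyclopropanols with internal alkynes to cyclopent-2-enols, copper-catalysed conjugate additions of zinc homoenolates, and copper–bisphosphine alkylative aldol additions of zinc-derived nucleophiles to ketones.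

Step 4
Reactants: 10 (5R)-5-hydroxy-N-methoxy-N-methyl-5-(propan-2-yl)-2-(prop-2-en-1-yl)cyclopent-1-ene-1-carboxamide
Product: 12 (5R)-5-hydroxy-5-(propan-2-yl)-2-(prop-2-en-1-yl)cyclopent-1-ene-1-carbaldehyde, via aluminium hemiaminal 11 (not isolated)
Conditions: iBu2AlH (2.5 equiv), THF, −78 °C; aq. Rochelle salt
Reagents that add atoms: none
Why: Weinreb amide reduction, in which the first equivalent of hydride is spent on the hydroxyl and the second gives a chelated tetrahedral aluminate that only collapses to the aldehyde on work-up; the carbinol centre is untouched.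

Step 5
Reactants: 12 (5R)-5-hydroxy-5-(propan-2-yl)-2-(prop-2-en-1-yl)cyclopent-1-ene-1-carbaldehyde
Product: 15 (1R,2R,5R)-2-hydroxy-5-methyl-2-(propan-2-yl)-5-(prop-2-en-1-yl)cyclopentane-1-carbaldehyde, via silyl enol ether 13 (not isolated), via formyl epimer 14 (not isolated)
Conditions: MeMgBr (3 equiv), CuBr·SMe2 (10 mol %), TMSCl (3 equiv), DMPU, THF, −78 → −40 °C; 1 M HCl, THF, 0 °C; then DBU (0.2 equiv), CH2Cl2, 23 °C
Reagents that add atoms: methylmagnesium bromide, C[Mg]Br
Why: Copper-catalysed, TMSCl-accelerated conjugate addition of the Grignard reagent to the β,β-disubstituted enal, in which methyl enters anti to the isopropyl group and on the face of the magnesium alkoxide of the neighbouring stereocentre (1,3-induction as in 5-substituted cyclopentene carbaldehydes) to create the quaternary centre, after which DBU equilibrates the enolisable formyl centre through its enolate to the isomer trans to isopropyl and allyl and hydrogen-bonded to the cis hydroxyl.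

Step 6
Reactants: 15 (1R,2R,5R)-2-hydroxy-5-methyl-2-(propan-2-yl)-5-(prop-2-en-1-yl)cyclopentane-1-carbaldehyde
Product: 17 (1R,2S,3R)-2-[(1S)-1-hydroxy-3-methylbut-3-en-1-yl]-3-methyl-1-(propan-2-yl)-3-(prop-2-en-1-yl)cyclopentan-1-ol, via diisopinocampheylborinate 16 (not isolated)
Conditions: (−)-Ipc2BOMe, CH2=C(CH3)CH2MgCl, Et2O, −78 → 23 °C; then 15, −78 °C; NaOH, H2O2, 0 → 23 °C
Reagents that add atoms: 2-methylallylmagnesium chloride, CC(=C)C[Mg]Cl
Why: Brown methallylboration through a closed chair transition state, in which the reagent derived from (+)-α-pinene attacks the Si face of the aldehyde to give the (1S)-carbinol while the hindered tertiary hydroxyl is inert at −78 °C.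

Step 7
Reactants: 17 (1R,2S,3R)-2-[(1S)-1-hydroxy-3-methylbut-3-en-1-yl]-3-methyl-1-(propan-2-yl)-3-(prop-2-en-1-yl)cyclopentan-1-ol
Product: 18 (3R,3aS,4S,8aR)-6,8a-dimethyl-3-(propan-2-yl)-1,2,3,3a,4,5,8,8a-octahydroazulene-3,4-diol
Conditions: second-generation Grubbs catalyst (5 mol %), CH2Cl2 (0.005 M), 40 °C
Reagents that add atoms: none
Why: Ring-closing metathesis between the allyl group and the 1,1-disubstituted methallyl alkene closes the seven-membered ring as the trisubstituted C8=C9 alkene, and because the two chains are trans on the cyclopentane the hydroazulene is trans-fused; no stereocentre is formed or touched.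

Step 8
Reactants: 18 (3R,3aS,4S,8aR)-6,8a-dimethyl-3-(propan-2-yl)-1,2,3,3a,4,5,8,8a-octahydroazulene-3,4-diol
Product: 19 (3R,3aS,4S,8aR)-3-hydroxy-6,8a-dimethyl-3-(propan-2-yl)-1,2,3,3a,4,5,8,8a-octahydroazulen-4-yl benzoate
Conditions: BzCl (1.2 equiv), pyridine, DMAP (0.1 equiv), CH2Cl2, 0 → 23 °C
Reagents that add atoms: benzoyl chloride, O=C(Cl)c1ccccc1
Why: DMAP-catalysed acylation, in which the secondary hydroxyl reacts and the tertiary hydroxyl next to the isopropyl group does not; configuration is retained.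

Step 9
Reactants: 19 (3R,3aS,4S,8aR)-3-hydroxy-6,8a-dimethyl-3-(propan-2-yl)-1,2,3,3a,4,5,8,8a-octahydroazulen-4-yl benzoate
Product: 20 (1R,4R,5S,6S,8R,9S)-8,9-epoxy-4-hydroxydaucan-6-yl benzoate
Conditions: mCPBA (1.1 equiv), NaHCO3, CH2Cl2, 0 °C
Reagents that add atoms: 3-chloroperoxybenzoic acid, OOC(=O)c1cccc(Cl)c1
Why: Prilezhaev epoxidation of the only alkene, in which the peracid is expected to add to the α face, opposite the axial angular methyl group two bonds from C9, giving the (8R,9S)-oxirane, while the bicarbonate buffer keeps the tertiary hydroxyl from opening the epoxide.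

**Compound list**

1 | pent-1-en-4-yne | C=CCC#C | starting material
2 | lithium pent-4-en-1-yn-1-ide | [Li]C#CCC=C | intermediate
3 | N-methoxy-N-methylhex-5-en-2-ynamide | C=CCC#CC(=O)N(C)OC | intermediate
4 | methyl 2-methylpropanoate | COC(=O)C(C)C | starting material
5 | 1-(propan-2-yl)cyclopropan-1-ol | CC(C)C1(O)CC1 | intermediate
6 | zinc bis[1-(propan-2-yl)cyclopropan-1-olate] | CC(C)C1(CC1)O[Zn]OC1(CC1)C(C)C | intermediate
7 | bis(4-methyl-3-oxopentyl)zinc (zinc homoenolate) | CC(C)C(=O)CC[Zn]CCC(=O)C(C)C | intermediate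
8 | alkenylzinc adduct: zinc on the amide-bearing alkene carbon, cis to the 4-methyl-3-oxopentyl chain, second ligand on zinc 4-methyl-3-oxopentyl | C=CC/C(CCC(=O)C(C)C)=C(/[Zn]CCC(=O)C(C)C)C(=O)N(C)OC | intermediate
9 | (4-methyl-3-oxopentyl)zinc (1R)-2-[methoxy(methyl)carbamoyl]-1-(propan-2-yl)-3-(prop-2-en-1-yl)cyclopent-2-en-1-olate | CC(C)[C@]1(O[Zn]CCC(=O)C(C)C)CCC(CC=C)=C1C(=O)N(C)OC | intermediate
10 | (5R)-5-hydroxy-N-methoxy-N-methyl-5-(propan-2-yl)-2-(prop-2-en-1-yl)cyclopent-1-ene-1-carboxamide | CC(C)[C@]1(O)CCC(CC=C)=C1C(=O)N(C)OC | intermediate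
11 | aluminium hemiaminal: 10 with O–Al(iBu)2 on the carbinol oxygen and the amide carbon reduced to CH[OAl(iBu)2][N(OMe)Me] | CC(C)[C@]1(O[Al](CC(C)C)CC(C)C)CCC(CC=C)=C1C(O[Al](CC(C)C)CC(C)C)N(C)OC | intermediate
12 | (5R)-5-hydroxy-5-(propan-2-yl)-2-(prop-2-en-1-yl)cyclopent-1-ene-1-carbaldehyde | CC(C)[C@]1(O)CCC(CC=C)=C1C=O | intermediate
13 | silyl enol ether: trimethylsilyl enol ether at the formyl carbon of 15, tertiary oxygen as its bromomagnesium alkoxide | CC(C)[C@]1(O[Mg]Br)CC[C@](C)(CC=C)C1=CO[Si](C)(C)C | intermediate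
14 | (1S,2R,5R)-2-hydroxy-5-methyl-2-(propan-2-yl)-5-(prop-2-en-1-yl)cyclopentane-1-carbaldehyde (formyl epimer of 15) | CC(C)[C@]1(O)CC[C@](C)(CC=C)[C@@H]1C=O | intermediate
15 | (1R,2R,5R)-2-hydroxy-5-methyl-2-(propan-2-yl)-5-(prop-2-en-1-yl)cyclopentane-1-carbaldehyde | CC(C)[C@]1(O)CC[C@](C)(CC=C)[C@H]1C=O | intermediate
16 | diisopinocampheylborinate ester of 17 at the secondary oxygen | CC(C)[C@]1(O)CC[C@](C)(CC=C)[C@H]1[C@@H](OB([C@@H]2C[C@@H]3C[C@H]([C@H]2C)C3(C)C)[C@@H]2C[C@@H]3C[C@H]([C@H]2C)C3(C)C)CC(C)=C | intermediate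
17 | (1R,2S,3R)-2-[(1S)-1-hydroxy-3-methylbut-3-en-1-yl]-3-methyl-1-(propan-2-yl)-3-(prop-2-en-1-yl)cyclopentan-1-ol | CC(C)[C@]1(O)CC[C@](C)(CC=C)[C@H]1[C@@H](O)CC(C)=C | intermediate
18 | (3R,3aS,4S,8aR)-6,8a-dimethyl-3-(propan-2-yl)-1,2,3,3a,4,5,8,8a-octahydroazulene-3,4-diol (trans-fused dauc-8-ene-4β,6α-diol) | CC(C)[C@]1(O)CC[C@]2(C)CC=C(C)C[C@H](O)[C@H]21 | intermediate
19 | (3R,3aS,4S,8aR)-3-hydroxy-6,8a-dimethyl-3-(propan-2-yl)-1,2,3,3a,4,5,8,8a-octahydroazulen-4-yl benzoate | CC(C)[C@]1(O)CC[C@]2(C)CC=C(C)C[C@H](OC(=O)c3ccccc3)[C@H]21 | intermediate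
20 | (1R,4R,5S,6S,8R,9S)-8,9-epoxy-4-hydroxydaucan-6-yl benzoate (8α,9α-epoxide of 19; CNP0340059.1) | CC(C)[C@]1(O)CC[C@]2(C)C[C@@H]3O[C@]3(C)C[C@H](OC(=O)c3ccccc3)[C@H]21 | target

**Step count and risks**

Total step count: 9. Longest linear sequence: 8 steps (1 → 3 → 10 → 12 → 15 → 17 → 18 → 19 → 20).

Steps most likely to fail:

Step 3 (the annulation is new in this form; reactivity of the chelated homoenolate and the enantioselectivity of the ring-closing addition are both untested). The fallback sets out from 3 and 5 and gives up asymmetric catalysis: the two are joined under achiral cobalt–diphosphine catalysis of the type known for cyclopropanol–alkyne annulation (CoBr2, 1,2-bis(diphenylphosphino)ethane, DABCO, MeCN, 60 °C), which gives 10 as the racemate, that is together with (5S)-5-hydroxy-N-methoxy-N-methyl-5-(propan-2-yl)-2-(prop-2-en-1-yl)cyclopent-1-ene-1-carboxamide F1. The racemate is resolved by preparative chromatography on a chiral stationary phase, and the route is rejoined at 10.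

Step 5 (conjugate addition to a tetrasubstituted enal flanked by a quaternary carbinol may be too slow or give 1,2-addition). The fallback sets out from 12 and delivers the methyl carbon intramolecularly from the tertiary oxygen. Silylation with (bromomethyl)chlorodimethylsilane (Et3N, DMAP, CH2Cl2) gives (5R)-5-{[(bromomethyl)dimethylsilyl]oxy}-5-(propan-2-yl)-2-(prop-2-en-1-yl)cyclopent-1-ene-1-carbaldehyde F2. Bu3SnH and AIBN in benzene at 80 °C then generate the silylmethyl radical, which adds to the β-carbon of the enal on the oxygen face (the 6-endo mode, favoured because the proximal carbon is fully substituted and the product radical is α to the formyl group) to give the bicyclic siloxane aldehyde F3. Protodesilylation with TBAF in DMF at 70 °C turns the Si–CH2 group into the methyl group and frees the hydroxyl, and DBU equilibration of the formyl centre as in step 5 rejoins the route at 15.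

Step 9 (facial selectivity of the peracid on the flexible seven-membered ring, and acid sensitivity of the product). The fallback sets out from 18 and lets the 6α-hydroxyl direct the oxidant before it is acylated. VO(acac)2 and t-BuOOH in CH2Cl2 at 0 °C epoxidise the homoallylic alcohol on the face of the secondary hydroxyl to give (1R,4R,5S,6S,8R,9S)-8,9-epoxydaucane-4,6-diol F4. BzCl, pyridine and DMAP then acylate the secondary hydroxyl, and the route is rejoined at 20.

**Further compounds**

F1 | step 3 | (5S)-5-hydroxy-N-methoxy-N-methyl-5-(propan-2-yl)-2-(prop-2-en-1-yl)cyclopent-1-ene-1-carboxamide | CC(C)[C@@]1(O)CCC(CC=C)=C1C(=O)N(C)OC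
F2 | step 5 | (5R)-5-{[(bromomethyl)dimethylsilyl]oxy}-5-(propan-2-yl)-2-(prop-2-en-1-yl)cyclopent-1-ene-1-carbaldehyde | CC(C)[C@]1(O[Si](C)(C)CBr)CCC(CC=C)=C1C=O
F3 | step 5 | bicyclic siloxane aldehyde: cyclopentane of 15 in which the C-methyl carbon is a CH2 bridged through SiMe2 to the tertiary oxygen | CC(C)[C@@]12CC[C@@](CC=C)(C[Si](C)(C)O1)[C@H]2C=O
F4 | step 9 | (1R,4R,5S,6S,8R,9S)-8,9-epoxydaucane-4,6-diol | CC(C)[C@]1(O)CC[C@]2(C)C[C@@H]3O[C@]3(C)C[C@H](O)[C@H]21
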